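Count the J that arrives.

| flask | Z | J | remark | time |
|---|---|---|---|---|
| green | 10 mM | 1.1 equiv | run made earlier |  |
| grey | 10 mM | 5.6 equiv | run made earlier |  |
| delta | 10 mM | 1.50 equiv |  | 25 h |
| gamma | 10 mM | 4.00 equiv |  | 25 h |
| epsilon | 10 mM | 0.800 equiv |  | 25 h |

| run | time / h | L / % | G / % | Z / % |
|---|---|---|---|---|
| green | 3.00 | 0 | 43.2 | 21.3 |
| green | 6.00 | 0 | 44.2 | 23.3 |
| green | 10.0 | 0 | 43.4 | 21.6 |
| green | 12.0 | 0.1 | 43.3 | 20.4 |
| grey | 3.00 | 5.2 | 33.4 | 1.8 |
| grey | 6.00 | 1.2 | 32.9 | 1.8 |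
| grey | 10.0 | 0.1 | 30.5 | 4.2 |
| grey | 12.0 | 0 | 30.6 | 5.7 |

(scatter of a reading: 1 percentage point)

- candidate steps: Z <-> X; J + G -> Q; 2 J -> E; Z + J -> G; J + Q <-> L

- which of these holds the largest part of the Z at the end of delta (Z / Q / L / G)
- which of these holds the largest part of the Z at the end of gamma (Z / Q / L / G)
- which of these holds the largest part of the Z at the end of epsilon (Z / Q / L / G)
- how much L is there at the end of delta, in percent of the Z charged

In the first instants J meets Z (Z + J → G), then G (J + G → Q), and itself (2 J → E), while Z also slips into X (Z ⇌ X). The first readings come late: green's G reads 43.2% at 3.00 h and 43.3% at 12.0 h. The middle shows in grey, where L, made from J + Q, falls from 5.2% at 3.00 h to 0.1% at 10.0 h. At the end, L reads 0% in grey, so delta at 25 h is reckoned to hold none. What matters then is the unread share, taken from the last readings: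

U = 100% − Z − G − L: green 36.2%, grey 63.7%

In green, G + 2U comes to 116%, against 1.1 equiv of J charged, so U holds X as well as Q. Grey allows X/Z up to 11.2. X = Z is taken here as a guess of order ten to the zero, which gives Q = U − Z:

Q: green 15.8%, grey 58.0%

Delivered J, D = G + 2Q: green 74.9%, grey 147%

On logarithms, the delivery exponent, the power of the J charge that D follows:

s = ln(D ratio)/ln(charge ratio) = 0.413

Likewise Q follows D with power 1.94. This reckoning then gives:

delta: D 85.1%, Q 20.2%, G 44.6%

gamma: D 128%, Q 44.3%, G 38.9%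

epsilon: D 65.7%, Q 12.3%, G 41.1%

The forecast named Q for delta, Q for gamma, G for epsilon, and L 0%: “Delta (1.5 equiv) should deliver about 1.3 equiv”. On delta it parts from the reckoning above, which puts G first.

Delta ends with G 45.8%, Q 19.7%, Z 17.7% and L 0%, so G leads; gamma gives Q and epsilon G. Beside Z in delta stands X at 16.8% at 25.0 h, while J, the limiting reagent, is at 0% of its charge. The exponent 0.413 gave delta D = 85.1%; the flask's G + 2Q is 85.2%.

    Z ⇌ X (K = 0.950, k = 0.00640 s⁻¹)
    J + G → Q (k = 0.190 M⁻¹ s⁻¹)
    2 J → E (k = 0.220 M⁻¹ s⁻¹)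
    Z + J → G (k = 0.590 M⁻¹ s⁻¹)
    J + Q ⇌ L (K = 1100 M⁻¹, k = 1.00 M⁻¹ s⁻¹)

For delta's charges with 6.00 equiv of J, 0.413 gives D = 151%, hence Q 61.3% and G 28.4%. That flask computes to Q 65.8% and G 28.9%, with Q holding most.

The data are calculated for an exercise; scatter was added.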